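The ten-membered carbocycle is disconnected at C7–C8. The trans-fused α-methylene-γ-butyrolactone (O–C6, C7, C11=C13, C12) and the C8 carbinol beside C7 make up a homoallylic alcohol, the retron of a carbonyl allylation. The precursor is thus an open chain: a (5R)-3-(bromomethyl)furan-2(5H)-one whose C6 carries the (Z,Z)-diene chain ending in the C9-acyloxy C8 aldehyde. CrCl2 converts the allylic bromide into an allylchromium that attacks the aldehyde through C7; this one operation closes the ring, forms C7–C8, moves the alkene to C11=C13 and sets C7 and C8. C8 is then inverted as its isobutyrate is installed.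

Key step: step 15

Remark on numbering: germacranolide numbering is used throughout. C6 carries the lactone oxygen, C7 carries C11, C8 the isobutyrate, C9 the 2-hydroxyisobutyrate, C10 the CH2OH carbon C14, C4 the methyl C15; C12 is the lactone carbonyl and C13 the exocyclic methylene.
Assumption: β-isocupreidine is taken to attack aldehyde 7 with the facial sense it shows with aliphatic aldehydes, and the ProPhenol antipode is chosen to give the R carbinol; if either sense is opposite, the pseudo-enantiomeric catalyst or the antipodal ligand is used.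

Step 1
Reactants: 1 hex-1-en-5-yne; 2 N-methoxy-N-methylcarbamoyl chloride
Product: 4 N-methoxy-N-methylhept-6-en-2-ynamide, via lithium hex-5-en-1-yn-1-ide 3 (not isolated)
Conditions: n-BuLi, THF, −78 °C; then 2, −78 to 0 °C
Reagents that add atoms: none
Why: Deprotonation of the terminal alkyne and acylation of the lithium acetylide by the carbamoyl chloride should give the alkynyl Weinreb amide (acetylide acylation).

Step 2
Reactants: 4 N-methoxy-N-methylhept-6-en-2-ynamide
Product: 5 (2Z)-N-methoxy-N,3-dimethylhepta-2,6-dienamide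
Conditions: Me2CuLi (from MeLi and CuI), THF, −78 °C; sat. aq. NH4Cl at −78 °C
Reagents that add atoms: lithium dimethylcuprate, [Li+].C[Cu-]C
Why: syn-Carbocupration of the ynamide at low temperature and protonation with retention should place C3 cis to C6 across C4=C5, giving the Z trisubstituted alkene (conjugate addition of an organocuprate to an alkynoic acid derivative).

Step 3
Reactants: 6 1,1,1,3,3,3-hexafluoropropan-2-yl acrylate; 7 2,2-dimethoxyacetaldehyde
Product: 8 1,1,1,3,3,3-hexafluoropropan-2-yl (3S)-3-hydroxy-4,4-dimethoxy-2-methylidenebutanoate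
Conditions: β-isocupreidine (10 mol%), DMF, −55 °C
Reagents that add atoms: none
Why: An enantioselective Morita–Baylis–Hillman reaction should join C9 to C10, the bifunctional cinchona amine catalyst selecting the aldehyde face so that C9 is set S.

Step 4
Reactants: 5 (2Z)-N-methoxy-N,3-dimethylhepta-2,6-dienamide; 8 the Morita–Baylis–Hillman adduct
Product: 9 1,1,1,3,3,3-hexafluoropropan-2-yl (2E,6Z)-2-[(1S)-1-hydroxy-2,2-dimethoxyethyl]-8-[methoxy(methyl)amino]-6-methyl-8-oxoocta-2,6-dienoate
Conditions: second-generation Hoveyda–Grubbs catalyst (5–10 mol%), 1,4-benzoquinone (10 mol%), excess 8, CH2Cl2, 40 °C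
Reagents that add atoms: none
Why: Cross-metathesis of the terminal alkene with the 2-substituted acrylate is driven by loss of ethene and should be thermodynamically controlled, placing C2 trans to the ester carbon C14 and cis to C9, while the trisubstituted enamide alkene stays inert.

Step 5
Reactants: 9 the cross-metathesis product
Product: 10 (2Z,6Z,8S)-8-hydroxy-7-(hydroxymethyl)-9,9-dimethoxy-3-methylnona-2,6-dienal
Conditions: iBu2AlH (excess), CH2Cl2, −78 °C; aq. KNaC4H4O6 work-up
Reagents that add atoms: none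
Why: iBu2AlH should reduce the activated enoate ester to the allylic alcohol by 1,2-reduction and stop at the chelated tetrahedral intermediate of the Weinreb amide, which releases the (Z)-enal on work-up (hydride reduction).

Step 6
Reactants: 10 the enal diol
Product: 11 (2Z,6Z,8S)-7-{[tert-butyl(dimethyl)silyl]oxymethyl}-8-hydroxy-9,9-dimethoxy-3-methylnona-2,6-dienal
Conditions: TBSCl (1.05 equiv), imidazole, CH2Cl2, 0 °C
Reagents that add atoms: tert-butyldimethylsilyl chloride, CC(C)(C)[Si](C)(C)Cl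
Why: The primary allylic C14 hydroxyl should be silylated much faster than the hindered secondary C9 hydroxyl (selective silylation).

Step 7
Reactants: 11 the silylated enal; 12 triethyl(prop-2-yn-1-yloxy)silane
Product: 13 (4R,5Z,9Z,11S)-10-{[tert-butyl(dimethyl)silyl]oxymethyl}-12,12-dimethoxy-6-methyl-1-(triethylsilyloxy)dodeca-5,9-dien-2-yne-4,11-diol
Conditions: Me2Zn, (S,S)-ProPhenol (20 mol%), Ph3P=O (40 mol%), toluene, 0–4 °C
Reagents that add atoms: none
Why: Zinc–ProPhenol-catalysed enantioselective addition of the alkynylzinc to the enal should set C6 as R under catalyst control (asymmetric alkynylation of an aldehyde).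

Step 8
Reactants: 13 the propargylic alcohol
Product: 15 (2Z,4R,5Z,9Z,11S)-10-{[tert-butyl(dimethyl)silyl]oxymethyl}-3-iodo-12,12-dimethoxy-6-methyl-1-(triethylsilyloxy)dodeca-2,5,9-triene-4,11-diol, via cyclic alkenylaluminate 14 (not isolated)
Conditions: NaAlH2(OCH2CH2OMe)2, THF, 0 °C to rt; EtOAc; then I2, THF, −78 °C
Reagents that add atoms: iodine, [I][I]
Why: Alkoxide-directed trans-hydroalumination of the propargylic alcohol should deliver hydride to C7 and aluminium to C11, and iodinolysis with retention then gives the vinyl iodide with iodine cis to C6.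

Step 9
Reactants: 15 the (Z)-iodo allylic alcohol
Product: 16 (5R)-5-[(1Z,5Z,7S)-6-{[tert-butyl(dimethyl)silyl]oxymethyl}-7-hydroxy-8,8-dimethoxy-2-methylocta-1,5-dien-1-yl]-3-[(triethylsilyloxy)methyl]furan-2(5H)-one
Conditions: PdCl2(PPh3)2 (5 mol%), CO (1 atm), K2CO3, N2H4·H2O (cat.), THF, rt
Reagents that add atoms: carbon monoxide, [C-]#[O+]
Why: Oxidative addition to zerovalent palladium, CO insertion and capture of the acylpalladium by the cis C6 hydroxyl should close the butenolide without touching C6 (carbonylative lactonisation of a (Z)-3-iodoallylic alcohol).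

Step 10
Reactants: 17 2-hydroxy-2-methylpropanoic acid
Product: 19 2-methyl-2-(triethylsilyloxy)propanoic acid, via triethylsilyl 2-methyl-2-(triethylsilyloxy)propanoate 18 (not isolated)
Conditions: TESCl (2.2 equiv), imidazole, DMF, rt; then K2CO3, MeOH/H2O, 0 °C; acidify to pH 4
Reagents that add atoms: chlorotriethylsilane, CC[Si](Cl)(CC)CC
Why: Exhaustive silylation followed by selective hydrolysis of the labile silyl ester should leave the tertiary triethylsilyl ether in place (silylation and selective desilylation).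

Step 11
Reactants: 16 the butenolide alcohol; 19 2-methyl-2-(triethylsilyloxy)propanoic acid
Product: 20 (2S,3Z,7Z)-3-{[tert-butyl(dimethyl)silyl]oxymethyl}-1,1-dimethoxy-7-methyl-8-{(2R)-5-oxo-4-[(triethylsilyloxy)methyl]-2,5-dihydrofuran-2-yl}octa-3,7-dien-2-yl 2-methyl-2-(triethylsilyloxy)propanoate
Conditions: 2-methyl-6-nitrobenzoic anhydride, DMAP, iPr2NEt, CH2Cl2, 0 °C to rt
Reagents that add atoms: none
Why: Mixed-anhydride activation with nucleophilic catalysis should acylate the hindered C9 hydroxyl, the only free hydroxyl, without change at C9, the low temperature guarding the base-sensitive C6 position (esterification through a mixed anhydride).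

Step 12
Reactants: 20 the C9 ester
Product: 21 (2S,3Z,7Z)-3-{[tert-butyl(dimethyl)silyl]oxymethyl}-8-[(2R)-4-(hydroxymethyl)-5-oxo-2,5-dihydrofuran-2-yl]-1,1-dimethoxy-7-methylocta-3,7-dien-2-yl 2-methyl-2-(triethylsilyloxy)propanoate
Conditions: PPTS (cat.), MeOH/CH2Cl2, 0 °C
Reagents that add atoms: none
Why: The primary triethylsilyl ether should solvolyse far faster than the primary tert-butyldimethylsilyl ether and the hindered tertiary triethylsilyl ether, while the dimethyl acetal only exchanges with the solvent (selective acid-catalysed desilylation).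

Step 13
Reactants: 21 the C13 alcohol
Product: 22 (2S,3Z,7Z)-8-[(2R)-4-(bromomethyl)-5-oxo-2,5-dihydrofuran-2-yl]-3-{[tert-butyl(dimethyl)silyl]oxymethyl}-1,1-dimethoxy-7-methylocta-3,7-dien-2-yl 2-methyl-2-(triethylsilyloxy)propanoate
Conditions: CBr4, PPh3, CH2Cl2, 0 °C
Reagents that add atoms: carbon tetrabromide, BrC(Br)(Br)Br
Why: The Appel reaction should convert the primary allylic alcohol into the bromide under neutral conditions that leave the acetal, the silyl ethers and the butenolide untouched.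

Step 14
Reactants: 22 the allylic bromide acetal
Product: 24 (2S,3Z,7Z)-8-[(2R)-4-(bromomethyl)-5-oxo-2,5-dihydrofuran-2-yl]-3-{[tert-butyl(dimethyl)silyl]oxymethyl}-7-methyl-1-oxoocta-3,7-dien-2-yl 2-methyl-2-(triethylsilyloxy)propanoate, via collidinium N,O-acetal triflate 23 (not isolated)
Conditions: TESOTf, 2,4,6-collidine, CH2Cl2, 0 °C; then H2O
Reagents that add atoms: water, O
Why: The silyl triflate should ionise the acetal, collidine traps the oxocarbenium ion as a pyridinium salt and water hydrolyses it under non-acidic conditions that spare the silyl ethers, the allylic bromide and the lactone (chemoselective acetal cleavage).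

Step 15
Reactants: 24 the bromo aldehyde
Product: 26 (1(10)Z,4Z,6R,7R,8R,9S)-14-[tert-butyl(dimethyl)silyl]oxy-8-hydroxy-9-[2-methyl-2-(triethylsilyloxy)propanoyloxy]germacra-1(10),4,11(13)-trien-12,6-olide (8α-alcohol, H-6β, H-7α), via allylchromium dichloride 25 (not isolated)
Conditions: CrCl2 (10 equiv), THF, rt, syringe-pump addition of 24 (final 2 mM)
Reagents that add atoms: none
Why: Two equivalents of CrCl2 (divalent chromium) reduce the allylic C13–Br bond to the η1-allylchromium 25 (trivalent chromium), which adds through its γ-carbon C7 to the C8 aldehyde in a six-membered chair transition state and moves the double bond to C11=C13, unveiling the α-methylene lactone. The closest known reaction type is the intramolecular Nozaki–Hiyama–Kishi (Barbier-type) allylation used for macrocyclisation, together with the chromium-, zinc- or indium-mediated allylation of aldehydes by 3-(bromomethyl)furan-2(5H)-ones. The ten-membered carbocycle C1–C10 is closed in a 10-exo-trig mode with respect to the aldehyde, by SE2′ attack of the allyl unit. C7 is controlled by the C6 stereocentre, since C8 should bond to the butenolide face opposite to the C5 alkenyl substituent and so give the trans-fused lactone. C8 is controlled by the chair transition state of the ring-locked allylchromium, in which C6 is trans to CH2Cr (an E-crotyl-type reagent) and the aldehyde substituent is equatorial (7,8-anti), reinforced by Felkin–Anh addition anti to the C9 acyloxy group (8,9-anti), so the expected product is the 8R alcohol, the C8 epimer of the natural configuration, which step 16 corrects. The step needs ring closure to win over oligomerisation, secured by high dilution and slow addition, and insertion only into the allylic bromide in the presence of esters, silyl ethers and the aldehyde, which divalent chromium provides.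

Step 16
Reactants: 26 the 8α-alcohol; 27 2-methylpropanoic acid
Product: 28 (1(10)Z,4Z,6R,7S,8S,9S)-14-[tert-butyl(dimethyl)silyl]oxy-8-(2-methylpropanoyloxy)-9-[2-methyl-2-(triethylsilyloxy)propanoyloxy]germacra-1(10),4,11(13)-trien-12,6-olide
Conditions: PPh3, DIAD, toluene/THF, 0 °C to rt
Reagents that add atoms: none
Why: In the Mitsunobu esterification the C8 hydroxyl is activated as an alkoxyphosphonium ion and should be displaced by isobutyrate with SN2 inversion, turning 8R into the required 8S ester (the C7 descriptor changes from R to S by priority only).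

Step 17
Reactants: 28 the bis-silyl diester
Product: 29 (1(10)Z,4Z,6R,7S,8S,9S)-14-hydroxy-9-(2-hydroxy-2-methylpropanoyloxy)-8-(2-methylpropanoyloxy)germacra-1(10),4,11(13)-trien-12,6-olide (CNP0220567.2)
Conditions: HF·pyridine, pyridine, THF, 0 °C to rt
Reagents that add atoms: none
Why: Fluoride should cleave the primary tert-butyldimethylsilyl ether and the tertiary triethylsilyl ether under buffered, mildly acidic conditions that spare both esters and the α-methylene lactone (global desilylation).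

Compound list
1 | hex-1-en-5-yne | C=CCCC#C | starting material
2 | N-methoxy-N-methylcarbamoyl chloride | CON(C)C(Cl)=O | starting material
3 | lithium hex-5-en-1-yn-1-ide | C=CCCC#C[Li] | intermediate
4 | N-methoxy-N-methylhept-6-en-2-ynamide | C=CCCC#CC(=O)N(C)OC | intermediate
5 | (2Z)-N-methoxy-N,3-dimethylhepta-2,6-dienamide | C=CCC/C(C)=C\C(=O)N(C)OC | intermediate
6 | 1,1,1,3,3,3-hexafluoropropan-2-yl acrylate | C=CC(=O)OC(C(F)(F)F)C(F)(F)F | starting material
7 | 2,2-dimethoxyacetaldehyde | COC(OC)C=O | starting material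
8 | 1,1,1,3,3,3-hexafluoropropan-2-yl (3S)-3-hydroxy-4,4-dimethoxy-2-methylidenebutanoate | C=C(C(=O)OC(C(F)(F)F)C(F)(F)F)[C@H](O)C(OC)OC | intermediate
9 | 1,1,1,3,3,3-hexafluoropropan-2-yl (2E,6Z)-2-[(1S)-1-hydroxy-2,2-dimethoxyethyl]-8-[methoxy(methyl)amino]-6-methyl-8-oxoocta-2,6-dienoate | CON(C)C(=O)/C=C(/C)CC/C=C(/C(=O)OC(C(F)(F)F)C(F)(F)F)[C@H](O)C(OC)OC | intermediate
10 | (2Z,6Z,8S)-8-hydroxy-7-(hydroxymethyl)-9,9-dimethoxy-3-methylnona-2,6-dienal | O=C/C=C(/C)CC/C=C(/CO)[C@H](O)C(OC)OC | intermediate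
11 | (2Z,6Z,8S)-7-{[tert-butyl(dimethyl)silyl]oxymethyl}-8-hydroxy-9,9-dimethoxy-3-methylnona-2,6-dienal | O=C/C=C(/C)CC/C=C(/CO[Si](C)(C)C(C)(C)C)[C@H](O)C(OC)OC | intermediate
12 | triethyl(prop-2-yn-1-yloxy)silane | C#CCO[Si](CC)(CC)CC | starting material
13 | (4R,5Z,9Z,11S)-10-{[tert-butyl(dimethyl)silyl]oxymethyl}-12,12-dimethoxy-6-methyl-1-(triethylsilyloxy)dodeca-5,9-dien-2-yne-4,11-diol | CC[Si](CC)(CC)OCC#C[C@H](O)/C=C(/C)CC/C=C(/CO[Si](C)(C)C(C)(C)C)[C@H](O)C(OC)OC | intermediate
14 | sodium cyclic alkenylaluminate (O6–Al–C11 oxaaluminole ring; C9 hydroxyl drawn protonated) | [Na+].COCCO[Al-]1(OCCOC)O[C@H](/C=C(/C)CC/C=C(/CO[Si](C)(C)C(C)(C)C)[C@H](O)C(OC)OC)C=C1CO[Si](CC)(CC)CC | intermediate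
15 | (2Z,4R,5Z,9Z,11S)-10-{[tert-butyl(dimethyl)silyl]oxymethyl}-3-iodo-12,12-dimethoxy-6-methyl-1-(triethylsilyloxy)dodeca-2,5,9-triene-4,11-diol | CC[Si](CC)(CC)OC/C(I)=C/[C@H](O)/C=C(/C)CC/C=C(/CO[Si](C)(C)C(C)(C)C)[C@H](O)C(OC)OC | intermediate
16 | (5R)-5-[(1Z,5Z,7S)-6-{[tert-butyl(dimethyl)silyl]oxymethyl}-7-hydroxy-8,8-dimethoxy-2-methylocta-1,5-dien-1-yl]-3-[(triethylsilyloxy)methyl]furan-2(5H)-one | O=C1O[C@H](/C=C(/C)CC/C=C(/CO[Si](C)(C)C(C)(C)C)[C@H](O)C(OC)OC)C=C1CO[Si](CC)(CC)CC | intermediate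
17 | 2-hydroxy-2-methylpropanoic acid | CC(C)(O)C(=O)O | starting material
18 | triethylsilyl 2-methyl-2-(triethylsilyloxy)propanoate | CC[Si](CC)(CC)OC(C)(C)C(=O)O[Si](CC)(CC)CC | intermediate
19 | 2-methyl-2-(triethylsilyloxy)propanoic acid | CC[Si](CC)(CC)OC(C)(C)C(=O)O | intermediate
20 | (2S,3Z,7Z)-3-{[tert-butyl(dimethyl)silyl]oxymethyl}-1,1-dimethoxy-7-methyl-8-{(2R)-5-oxo-4-[(triethylsilyloxy)methyl]-2,5-dihydrofuran-2-yl}octa-3,7-dien-2-yl 2-methyl-2-(triethylsilyloxy)propanoate | O=C1O[C@H](/C=C(/C)CC/C=C(/CO[Si](C)(C)C(C)(C)C)[C@H](OC(=O)C(C)(C)O[Si](CC)(CC)CC)C(OC)OC)C=C1CO[Si](CC)(CC)CC | intermediate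
21 | (2S,3Z,7Z)-3-{[tert-butyl(dimethyl)silyl]oxymethyl}-8-[(2R)-4-(hydroxymethyl)-5-oxo-2,5-dihydrofuran-2-yl]-1,1-dimethoxy-7-methylocta-3,7-dien-2-yl 2-methyl-2-(triethylsilyloxy)propanoate | O=C1O[C@H](/C=C(/C)CC/C=C(/CO[Si](C)(C)C(C)(C)C)[C@H](OC(=O)C(C)(C)O[Si](CC)(CC)CC)C(OC)OC)C=C1CO | intermediate
22 | (2S,3Z,7Z)-8-[(2R)-4-(bromomethyl)-5-oxo-2,5-dihydrofuran-2-yl]-3-{[tert-butyl(dimethyl)silyl]oxymethyl}-1,1-dimethoxy-7-methylocta-3,7-dien-2-yl 2-methyl-2-(triethylsilyloxy)propanoate | O=C1O[C@H](/C=C(/C)CC/C=C(/CO[Si](C)(C)C(C)(C)C)[C@H](OC(=O)C(C)(C)O[Si](CC)(CC)CC)C(OC)OC)C=C1CBr | intermediate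
23 | collidinium N,O-acetal triflate of 22 (C8 bears OMe and N-linked 2,4,6-trimethylpyridinium; C8 epimers) | O=C1O[C@H](/C=C(/C)CC/C=C(/CO[Si](C)(C)C(C)(C)C)[C@H](OC(=O)C(C)(C)O[Si](CC)(CC)CC)C(OC)[n+]2c(C)cc(C)cc2C)C=C1CBr.[O-]S(=O)(=O)C(F)(F)F | intermediate
24 | (2S,3Z,7Z)-8-[(2R)-4-(bromomethyl)-5-oxo-2,5-dihydrofuran-2-yl]-3-{[tert-butyl(dimethyl)silyl]oxymethyl}-7-methyl-1-oxoocta-3,7-dien-2-yl 2-methyl-2-(triethylsilyloxy)propanoate | O=C1O[C@H](/C=C(/C)CC/C=C(/CO[Si](C)(C)C(C)(C)C)[C@H](OC(=O)C(C)(C)O[Si](CC)(CC)CC)C=O)C=C1CBr | intermediate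
25 | allylchromium dichloride from 24 (trivalent chromium on C13) | O=C1O[C@H](/C=C(/C)CC/C=C(/CO[Si](C)(C)C(C)(C)C)[C@H](OC(=O)C(C)(C)O[Si](CC)(CC)CC)C=O)C=C1C[Cr](Cl)Cl | intermediate
26 | (1(10)Z,4Z,6R,7R,8R,9S)-14-[tert-butyl(dimethyl)silyl]oxy-8-hydroxy-9-[2-methyl-2-(triethylsilyloxy)propanoyloxy]germacra-1(10),4,11(13)-trien-12,6-olide | C=C1C(=O)O[C@@H]2/C=C(/C)CC/C=C(/CO[Si](C)(C)C(C)(C)C)[C@H](OC(=O)C(C)(C)O[Si](CC)(CC)CC)[C@H](O)[C@@H]12 | intermediate
27 | 2-methylpropanoic acid | CC(C)C(=O)O | starting material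
28 | (1(10)Z,4Z,6R,7S,8S,9S)-14-[tert-butyl(dimethyl)silyl]oxy-8-(2-methylpropanoyloxy)-9-[2-methyl-2-(triethylsilyloxy)propanoyloxy]germacra-1(10),4,11(13)-trien-12,6-olide | C=C1C(=O)O[C@@H]2/C=C(/C)CC/C=C(/CO[Si](C)(C)C(C)(C)C)[C@H](OC(=O)C(C)(C)O[Si](CC)(CC)CC)[C@@H](OC(=O)C(C)C)[C@@H]12 | intermediate
29 | (1(10)Z,4Z,6R,7S,8S,9S)-14-hydroxy-9-(2-hydroxy-2-methylpropanoyloxy)-8-(2-methylpropanoyloxy)germacra-1(10),4,11(13)-trien-12,6-olide | C=C1C(=O)O[C@@H]2/C=C(/C)CC/C=C(/CO)[C@H](OC(=O)C(C)(C)O)[C@@H](OC(=O)C(C)C)[C@@H]12 | target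

Total step count: 17. Longest linear sequence: 15 steps (1, 2, 4–9, 11–17).

Steps most likely to fail

Step 15. Ring closure may lose to protonation of the allylchromium or to intermolecular coupling, or the tethered aldehyde may fail to reach the butenolide face anti to C5, eroding the control at C7 and C8. The fallback generates the allyl nucleophile catalytically from the allylic alcohol. It sets out from 21: the dimethyl acetal is cleaved with LiBF4 in wet MeCN to give (2S,3Z,7Z)-3-{[tert-butyl(dimethyl)silyl]oxymethyl}-8-[(2R)-4-(hydroxymethyl)-5-oxo-2,5-dihydrofuran-2-yl]-7-methyl-1-oxoocta-3,7-dien-2-yl 2-methyl-2-(triethylsilyloxy)propanoate F1. F1 is treated with Pd(OAc)2, PPh3 and Et3B in THF at high dilution; ionisation to a π-allylpalladium and transmetalation to boron should give an allylborane that cyclises through the same chair transition state. The route is rejoined at 26.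

Step 16. The C8 alkoxyphosphonium ion may eliminate, or be captured by the neighbouring C9 ester carbonyl, which would give retention or acyl scrambling. The fallback inverts C8 by oxidation and reduction and sets out from 26. Dess–Martin periodinane (NaHCO3, CH2Cl2, 0 °C) should give the ketone (1(10)Z,4Z,6R,7S,9S)-14-[tert-butyl(dimethyl)silyl]oxy-9-[2-methyl-2-(triethylsilyloxy)propanoyloxy]-8-oxogermacra-1(10),4,11(13)-trien-12,6-olide F2. LiAlH(OtBu)3 in THF at −78 °C should deliver hydride anti to the C9 acyloxy group (Felkin–Anh) and give the 8β-alcohol (1(10)Z,4Z,6R,7R,8S,9S)-14-[tert-butyl(dimethyl)silyl]oxy-8-hydroxy-9-[2-methyl-2-(triethylsilyloxy)propanoyloxy]germacra-1(10),4,11(13)-trien-12,6-olide F3. Acylation with isobutyric anhydride, DMAP and pyridine rejoins the route at 28.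

Step 4. Metathesis may stall on the hindered 1,1-disubstituted alkene of 8, or give E/Z mixtures and alkene migration. The fallback builds the trisubstituted alkene by olefination and the C9–C10 bond by an alkenyl–aldehyde coupling, and sets out from 5. OsO4 (cat.), NaIO4 and 2,6-lutidine (Lemieux–Johnson cleavage of the terminal alkene) should give (2Z)-N-methoxy-N,3-dimethyl-6-oxohex-2-enamide F4. Wittig reaction with methyl 2-iodo-2-(triphenylphosphoranylidene)acetate should give methyl (2Z,6Z)-2-iodo-8-[methoxy(methyl)amino]-6-methyl-8-oxoocta-2,6-dienoate F5. Coupling of F5 with aldehyde 7 using CrCl2, NiCl2 (cat.) and a chiral sulfonamide ligand, with retention of alkene geometry, should give methyl (2E,6Z)-2-[(1S)-1-hydroxy-2,2-dimethoxyethyl]-8-[methoxy(methyl)amino]-6-methyl-8-oxoocta-2,6-dienoate F6. F6 is reduced with iBu2AlH as in step 5 and the route is rejoined at 10.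

Further compounds
F1 | step 15 | (2S,3Z,7Z)-3-{[tert-butyl(dimethyl)silyl]oxymethyl}-8-[(2R)-4-(hydroxymethyl)-5-oxo-2,5-dihydrofuran-2-yl]-7-methyl-1-oxoocta-3,7-dien-2-yl 2-methyl-2-(triethylsilyloxy)propanoate | O=C1O[C@H](/C=C(/C)CC/C=C(/CO[Si](C)(C)C(C)(C)C)[C@H](OC(=O)C(C)(C)O[Si](CC)(CC)CC)C=O)C=C1CO
F2 | step 16 | (1(10)Z,4Z,6R,7S,9S)-14-[tert-butyl(dimethyl)silyl]oxy-9-[2-methyl-2-(triethylsilyloxy)propanoyloxy]-8-oxogermacra-1(10),4,11(13)-trien-12,6-olide | C=C1C(=O)O[C@@H]2/C=C(/C)CC/C=C(/CO[Si](C)(C)C(C)(C)C)[C@H](OC(=O)C(C)(C)O[Si](CC)(CC)CC)C(=O)[C@@H]12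
F3 | step 16 | (1(10)Z,4Z,6R,7R,8S,9S)-14-[tert-butyl(dimethyl)silyl]oxy-8-hydroxy-9-[2-methyl-2-(triethylsilyloxy)propanoyloxy]germacra-1(10),4,11(13)-trien-12,6-olide | C=C1C(=O)O[C@@H]2/C=C(/C)CC/C=C(/CO[Si](C)(C)C(C)(C)C)[C@H](OC(=O)C(C)(C)O[Si](CC)(CC)CC)[C@@H](O)[C@@H]12
F4 | step 4 | (2Z)-N-methoxy-N,3-dimethyl-6-oxohex-2-enamide | O=CCC/C(C)=C\C(=O)N(C)OC
F5 | step 4 | methyl (2Z,6Z)-2-iodo-8-[methoxy(methyl)amino]-6-methyl-8-oxoocta-2,6-dienoate | COC(=O)/C(I)=C/CC/C(C)=C\C(=O)N(C)OC
F6 | step 4 | methyl (2E,6Z)-2-[(1S)-1-hydroxy-2,2-dimethoxyethyl]-8-[methoxy(methyl)amino]-6-methyl-8-oxoocta-2,6-dienoate | COC(=O)/C(=C/CC/C(C)=C\C(=O)N(C)OC)[C@H](O)C(OC)OC
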